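## Structural features

The target is a flavanone: benzene ring A is fused through C4a–C8a to dihydropyranone ring C (O1, C2, C3, C4=O), and C2 carries an unsubstituted phenyl ring B. Ring A is hexasubstituted: oxygen on C8a (O1), C5 and C7 in a phloroglucinol pattern, and two identical 2,3-dihydroxybenzyl groups joined through CH2 to C6 and C8. C2 (S) is the only stereocentre and has no stereogenic neighbour. It is, however, a benzylic ether carbon β to the C4 ketone, so base (and, less readily, strong acid) can open ring C to the chalcone and erase it. The two catechols and the electron-rich ring A are sensitive to oxidation and to electrophiles, so every phenol should stay masked until the last step. The real difficulty is ring A: all six positions must be filled without ambiguity and the three oxygens told apart, because O1 is alkylated, O7 sits between two arylmethyl groups and O5 flanks the acylation site C4a. The key step uses the alternation of oxygen-bearing carbons (C5, C7, C8a) with carbon- or hydrogen-bearing ones (C6, C8, C4a): this maps onto a 3-alkoxy vinylketene (C7, C6, C5, C4a) and an ynol ether (C8, C8a). Stripped of its masks, the ring A precursor with hydrogen on C4a is symmetric about the C4a···C7 axis, so either flanking oxygen may become O1 as long as only one is unmasked.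

## Logic of the disconnections

**34 ⇒ 33.** The last cut removes the five O–CH2Ph bonds (on O7 and the four catechol oxygens) and the O5–ethyl bond. Keeping all six phenols masked avoids oxidation and base-induced ring opening in every earlier step. The gain is a neutral, lipophilic penultimate compound. The forward step needs one reagent that cleaves aryl benzyl ethers and the peri ethyl ether but leaves C2–O1 alone.

**33 ⇒ 31.** C4–C4a is cut. C4a is the only hydrogen-bearing carbon of ring A and lies between two oxygen-bearing carbons, so an acyl cation tethered through O1 can close only there, forming the six-membered ring C. This removes ring C and the ketone and leaves an open-chain acid. The forward step needs an activation mild enough for the benzylic ether at C2.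

**31 ⇒ 30 ⇒ 28 + 29.** After the acid/ester change, O1–C2 is cut. This sends the only stereocentre back to 29, which is purchased enantiopure, and leaves an achiral phenol. The forward step must be a clean SN2 displacement with inversion, which is why the (R) alcohol is taken, and 28 must carry exactly one free phenol.

**28 ⇒ 27 ⇒ 26.** The O–Si bond on C8a and the O–benzyl bond on C7 are adjusted. In 26 the C7 oxygen is free, the C8a oxygen silylated and the C5 oxygen ethylated, so capping the first and then unmasking the second raises no selectivity question. The forward steps must etherify a phenol lying between two arylmethyl groups without loss of silicon.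

**26 ⇒ 11 + 21.** The key cut: C7–C8, C8a–C4a and C6–C7. Ring A is taken apart into a four-carbon piece (C7, C6, C5, C4a) stored in the strained ring of 11 and a two-carbon piece (C8, C8a) in 21. A hexasubstituted benzene with three distinct oxygens becomes two small fragments, each carrying one arylmethyl group. The forward step needs a single orientation of the ketene–alkyne union.

**11 ⇒ 7 + 8.** The four-membered ring is cut at its C1–C2 and C3–C4 bonds (C3–C4 is C5–C6 of the target), a ketene–alkyne cycloaddition in reverse; 7 supplies the ketene through 9 and 10. The gain is a commercial ynol ether and a simple acid. The monosubstituted ketene must be trapped faster than it dimerises.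

**7 ⇒ 2 + 3.** The bond between the benzylic CH2 and the α-carbon of the acid is cut; the two-carbon unit comes from 3 by condensation, conjugate reduction and decarboxylation in one pot. The reduction must leave O-benzyl groups alone.

**21 ⇒ 16 + 17.** The O–Si bond and the bond between the benzylic CH2 and alkyne carbon C8 are cut; C8 comes from 17 and the arylmethyl group reaches it by a 1,2-shift. The gain is an ordinary ester. Addition of 18 to the ester carbonyl must outrun enolisation.

**16 ⇒ 14 ⇒ 2 + 12.** The C–C bond between the benzylic carbon and the carboxyl carbon is cut, which leads to the same aldehyde as the other branch, so both fragments diverge from 2. The one-carbon homologation must avoid the oxazole side path.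

**2 ⇒ 1.** The two O–benzyl bonds are cut, back to a commercial catechol aldehyde.

## Other disconnections considered

**Alternative 1:** The two CH2–aryl bonds at C6 and C8 are cut. Forward, (S)-pinocembrin A1 would be aminomethylated twice (Mannich reaction) to A2. On warming, A2 would lose its amine to give ring A ortho-quinone methides, and two equivalents of the boronic acid A3 would transfer their aryl groups to the methide carbons to give A4; hydrogenolysis would finish. In its favour: the whole flavanone with its stereocentre is bought, the oxygens need no differentiation, and the sequence is about three steps. On step economy this alternative is clearly the better plan. Against it: uncatalysed aryl transfer from a plain, ortho-substituted arylboronic acid to a quinone methide is the weak link of the class. It has to happen twice, in competition with re-addition of the amine and self-condensation of the methide. The heat and free amine needed are exactly the conditions under which a 5,7-dihydroxyflavanone opens to its chalcone and loses C2. In the chosen plan the stereocentre enters only after the high-temperature step. Both plans make equal use of the equivalence of C6 and C8.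

**Alternative 2:** Three ring A bonds are cut (C4a–C8a, C7–C8, C5–C6). Forward, the chiral diyne A5 and the siloxyalkyne 21 would cyclotrimerise on [Rh(cod)2]BF4 (cationic monovalent rhodium) with BINAP to give A6, closing rings A and C at once. In its favour: it forms more bonds and rings in one operation than the chosen key step, it needs no Friedel–Crafts step, and it uses the same alkyne 21 and the same oxygen labels (ethyl on O5, silicon on O7), so on convergence it is the better plan and on labelling the equal. Against it: A5 combines a secondary alkyl ynol ether β to a ketone (prone to retro-ene loss of ketene and to β-elimination) with an acyl ynol ether, so the precursor would probably cost more steps and care than both fragments of the chosen plan together. Nothing in A5 biases the orientation in which 21 inserts, so the isomer with silyloxy on C6 is a real prospect. The chiral ligand has no stereocentre to set. The chosen cascade is metal-free and its regiochemistry follows from polarisation alone.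

**Alternative 3:** C2–C3 is cut. Forward, the diazoketone A7 would lose N2 on Rh2(DOSP)4 (a divalent rhodium carboxylate dimer) of the sense that delivers the (2S) product, and the carbenoid carbon would insert into a benzylic C–H of an ortho O-benzyl group to give A8, closing ring C. In its favour: A7 has a symmetric ring A, so either ortho benzyl ether gives the same product. All oxygens carry benzyl, and one hydrogenolysis would end the synthesis. On protecting-group economy and mildness of the endgame it is better than the chosen plan. Against it: the carbenoid is of the acceptor-only type, for which this catalyst family gives its least reliable enantiocontrol. Attack on the ether oxygen to form an oxonium ylide, followed by 1,2-benzyl shift (Stevens rearrangement) to a benzofuranone, is a favoured competitor. Buchner addition to the many arene rings is a further risk. The chosen plan takes C2 from an enantiopure building block by an invertive displacement, which is the more secure way to set the only stereocentre; ring A of A7 would also rely on classical C-benzylation of a phloroglucinol.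

Key step: step 7

Remark on the chemistry: BCl3 cannot be expected to spare aryl benzyl ethers, so de-ethylation and debenzylation are merged into one final step. The structures of the key step were checked atom by atom against the target and stand. Ring A atoms are named by flavanone numbering (C4a, C5–C8, C8a) in all intermediates.

## Route

**Step 1**
Reactants: 1 2,3-dihydroxybenzaldehyde
Product: 2 2,3-bis(benzyloxy)benzaldehyde
Conditions: BnBr, K2CO3, DMF, 60 °C
Reagents that add atoms: benzyl bromide, BrCc1ccccc1
Why: Williamson etherification of both phenols; benzyl survives organolithiums, heat, fluoride, Mitsunobu conditions and mild acid, and leaves in the same final operation as the ethyl group.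

**Step 2**
Reactants: 2 2,3-bis(benzyloxy)benzaldehyde; 3 Meldrum's acid (2,2-dimethyl-1,3-dioxane-4,6-dione)
Product: 7 3-[2,3-bis(benzyloxy)phenyl]propanoic acid, via arylidene Meldrum's acid 4 (not isolated), via benzyl Meldrum's acid 5 (not isolated), via benzylmalonic acid 6 (not isolated)
Conditions: HCO2H/Et3N (5:2), 95 °C
Reagents that add atoms: water, O (formed in the condensation; supplies part of the carboxyl oxygen)
Why: Reductive Knoevenagel sequence in triethylammonium formate: condensation to 4, conjugate hydride transfer from formate to 5, hydrolysis to 6 and decarboxylation; no metal is present, so the benzyl ethers are safe.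

**Step 3**
Reactants: 7 3-[2,3-bis(benzyloxy)phenyl]propanoic acid; 8 ethoxyacetylene
Product: 11 4-[2,3-bis(benzyloxy)benzyl]-3-ethoxycyclobut-2-en-1-one (racemic), via acid chloride 9 (not isolated), via arylmethylketene 10 (not isolated)
Conditions: (COCl)2, cat. DMF, CH2Cl2, rt; evaporate; then 8 (3 equiv), Et3N (slow addition), Et2O, 0 °C → rt
Reagents that add atoms: none
Why: Dehydrochlorination of 9 gives aldoketene 10, which the excess of 8 traps in a ketene–alkyne [2+2] cycloaddition; the nucleophilic CH terminus of the ynol ether bonds to the ketene carbonyl carbon, so ethoxy ends on C3 next to the arylmethyl-bearing C4. The C4 stereocentre is racemic and is destroyed in step 7.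

**Step 4**
Reactants: 2 2,3-bis(benzyloxy)benzaldehyde; 12 p-toluenesulfonylmethyl isocyanide (TosMIC)
Product: 14 2-[2,3-bis(benzyloxy)phenyl]acetonitrile, via tosylvinylformamide 13 (not isolated)
Conditions: KOt-Bu, DME, −50 → −30 °C; then MeOH, reflux
Reagents that add atoms: none
Why: Van Leusen reductive cyanation: the TosMIC anion adds to the aldehyde, the oxazoline opens to 13, and methanolysis removes the formyl group and sulfinate to leave the homologous nitrile; low temperature in an aprotic solvent avoids the oxazole path.

**Step 5**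
Reactants: 14 2-[2,3-bis(benzyloxy)phenyl]acetonitrile
Product: 16 ethyl 2-[2,3-bis(benzyloxy)phenyl]acetate, via imidate hydrochloride 15 (not isolated)
Conditions: anhydrous HCl, EtOH, 0 °C → rt; then H2O, rt
Reagents that add atoms: ethanol, CCO; water, O
Why: Pinner reaction: the nitrile gives imidate salt 15, which water converts to the ethyl ester; aryl benzyl ethers tolerate ethanolic HCl at or below room temperature.

**Step 6**
Reactants: 16 ethyl 2-[2,3-bis(benzyloxy)phenyl]acetate; 17 dibromomethane
Product: 21 {3-[2,3-bis(benzyloxy)phenyl]prop-1-yn-1-yloxy}triisopropylsilane, via dibromomethyllithium 18 (not isolated), via lithium dibromoenolate 19 (not isolated), via lithium ynolate 20 (not isolated)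
Conditions: 17, LiTMP (lithium 2,2,6,6-tetramethylpiperidide), THF, −78 °C; 16; LiN(SiMe3)2; n-BuLi, −78 → 0 °C; TIPSCl, −78 °C → rt
Reagents that add atoms: triisopropylsilyl chloride, CC(C)[Si](Cl)(C(C)C)C(C)C
Why: Kowalski ynolate synthesis: 18 adds to the ester, the dibromoketone is held as enolate 19, and bromine–lithium exchange with 1,2-shift of the arylmethyl group gives ynolate 20. The bulky silyl chloride reacts at oxygen to give an isolable silyl ynol ether.

**Step 7**
Reactants: 11 4-[2,3-bis(benzyloxy)benzyl]-3-ethoxycyclobut-2-en-1-one; 21 {3-[2,3-bis(benzyloxy)phenyl]prop-1-yn-1-yloxy}triisopropylsilane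
Product: 26 2,6-bis[2,3-bis(benzyloxy)benzyl]-3-ethoxy-5-(triisopropylsilyloxy)phenol, via vinylketene 22 (not isolated), via vinylcyclobutenone 23 (not isolated), via dienylketene 24 (not isolated), via cyclohexadienone 25 (not isolated)
Conditions: 21 (1.3 equiv), toluene, 80 → 110 °C, sealed tube, argon
Reagents that add atoms: none
Why: This is a Danheiser benzannulation, the known cascade of cyclobutenones with siloxyalkynes that gives resorcinol monosilyl ethers. Heating opens 11 by a four-electron conrotatory electrocyclic reaction, driven by ring strain, to vinylketene 22, the C4 substituent rotating outward. The electron-rich alkyne carbon of 21 (the one bearing the arylmethyl group) attacks the electrophilic ketene carbon and the silyloxy-bearing carbon closes onto the ketene α-carbon, a regiospecific [2+2] cycloaddition that forms C7–C8 and C8a–C4a and gives 23. A second four-electron opening gives dienylketene 24, and ring A closes by a six-electron disrotatory electrocyclisation that forms C6–C7 and gives 25, which tautomerises to phenol 26. No stereocentre is created: the sp3 carbons of 11, 23 and 25 are all lost on aromatisation. The selectivity needed is the orientation of the ketene–alkyne union; the polarisation of the ynol ether fixes it, so both arylmethyl groups end ortho to the new C7 hydroxyl, silyloxy lands on C8a and ethoxy on C5. The three oxygens therefore emerge as free phenol, silyl ether and ethyl ether. A modest excess of 21 at moderate concentration should limit dimerisation of 22 and acylation of the hindered product phenol by the ketene.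

**Step 8**
Reactants: 26 2,6-bis[2,3-bis(benzyloxy)benzyl]-3-ethoxy-5-(triisopropylsilyloxy)phenol
Product: 27 {3-(benzyloxy)-2,4-bis[2,3-bis(benzyloxy)benzyl]-5-ethoxyphenoxy}triisopropylsilane
Conditions: NaH, BnBr, cat. Bu4NI, DMF, 0 °C → rt
Reagents that add atoms: benzyl bromide, BrCc1ccccc1
Why: Williamson etherification of the only free phenol (O7); the silyl group cannot migrate to a meta oxygen and the bulky triisopropylsilyl ether should resist the phenoxide at these temperatures.

**Step 9**
Reactants: 27 {3-(benzyloxy)-2,4-bis[2,3-bis(benzyloxy)benzyl]-5-ethoxyphenoxy}triisopropylsilane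
Product: 28 3-(benzyloxy)-2,4-bis[2,3-bis(benzyloxy)benzyl]-5-ethoxyphenol
Conditions: TBAF, AcOH, THF, 0 °C
Reagents that add atoms: none
Why: Fluoride cleaves the aryl Si–O bond; acetic acid buffers the electron-rich phenoxide against air oxidation, and all other ethers are inert.

**Step 10**
Reactants: 28 3-(benzyloxy)-2,4-bis[2,3-bis(benzyloxy)benzyl]-5-ethoxyphenol; 29 ethyl (R)-3-hydroxy-3-phenylpropanoate
Product: 30 ethyl (3S)-3-{3-(benzyloxy)-2,4-bis[2,3-bis(benzyloxy)benzyl]-5-ethoxyphenoxy}-3-phenylpropanoate
Conditions: PPh3, DIAD, toluene, 0 °C → rt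
Reagents that add atoms: none
Why: Mitsunobu reaction: the single phenol displaces the activated secondary benzylic alcohol by SN2 with inversion, so (R)-29 gives the (S) ether that becomes C2 of the target; a non-polar solvent and low temperature disfavour ionisation and β-elimination.

**Step 11**
Reactants: 30 ethyl (3S)-3-{3-(benzyloxy)-2,4-bis[2,3-bis(benzyloxy)benzyl]-5-ethoxyphenoxy}-3-phenylpropanoate
Product: 31 (3S)-3-{3-(benzyloxy)-2,4-bis[2,3-bis(benzyloxy)benzyl]-5-ethoxyphenoxy}-3-phenylpropanoic acid
Conditions: LiOH, THF/H2O, 0 °C → rt; then 1 M HCl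
Reagents that add atoms: lithium hydroxide, [Li+].[OH-]
Why: Saponification at low temperature, where hydroxide attack at the ester carbonyl should be faster than E1cB loss of the aryloxide; the carboxylate formed no longer eliminates and C2 is not involved.

**Step 12**
Reactants: 31 (3S)-3-{3-(benzyloxy)-2,4-bis[2,3-bis(benzyloxy)benzyl]-5-ethoxyphenoxy}-3-phenylpropanoic acid
Product: 33 (2S)-7-(benzyloxy)-6,8-bis[2,3-bis(benzyloxy)benzyl]-5-ethoxy-2-phenylchroman-4-one, via mixed trifluoroacetic anhydride 32 (not isolated)
Conditions: (CF3CO)2O, CH2Cl2, 0 °C → rt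
Reagents that add atoms: none
Why: Intramolecular Friedel–Crafts acylation through mixed anhydride 32: C4a is the only free position of ring A and is activated by two ortho oxygens and one para oxygen, so ring C closes at C4–C4a without a metal Lewis acid and C2 is untouched.

**Step 13**
Reactants: 33 (2S)-7-(benzyloxy)-6,8-bis[2,3-bis(benzyloxy)benzyl]-5-ethoxy-2-phenylchroman-4-one
Product: 34 (2S)-6,8-bis(2,3-dihydroxybenzyl)-5,7-dihydroxy-2-phenylchroman-4-one (CNP0059702.1)
Conditions: BCl3, C6HMe5, CH2Cl2, −78 → 0 °C; then MeOH/H2O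
Reagents that add atoms: none
Why: BCl3 cleaves the five aryl benzyl ethers at low temperature, with pentamethylbenzene as a non-basic trap for the benzyl cations, and on warming removes the ethyl group by chelation between the C4 carbonyl and O5 (peri-selective dealkylation). Ring B is an unactivated phenyl, so ionisation of C2–O1 is not expected and the (S) configuration should persist.

## Compound list

1 | 2,3-dihydroxybenzaldehyde | O=Cc1cccc(O)c1O | starting material
2 | 2,3-bis(benzyloxy)benzaldehyde | O=Cc1cccc(OCc2ccccc2)c1OCc1ccccc1 | intermediate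
3 | Meldrum's acid (2,2-dimethyl-1,3-dioxane-4,6-dione) | CC1(C)OC(=O)CC(=O)O1 | starting material
4 | 5-[2,3-bis(benzyloxy)benzylidene]-2,2-dimethyl-1,3-dioxane-4,6-dione | CC1(C)OC(=O)C(=Cc2cccc(OCc3ccccc3)c2OCc2ccccc2)C(=O)O1 | intermediate (not isolated)
5 | 5-[2,3-bis(benzyloxy)benzyl]-2,2-dimethyl-1,3-dioxane-4,6-dione | CC1(C)OC(=O)C(Cc2cccc(OCc3ccccc3)c2OCc2ccccc2)C(=O)O1 | intermediate (not isolated)
6 | 2-[2,3-bis(benzyloxy)benzyl]malonic acid | OC(=O)C(Cc1cccc(OCc2ccccc2)c1OCc1ccccc1)C(=O)O | intermediate (not isolated)
7 | 3-[2,3-bis(benzyloxy)phenyl]propanoic acid | OC(=O)CCc1cccc(OCc2ccccc2)c1OCc1ccccc1 | intermediate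
8 | ethoxyacetylene | CCOC#C | starting material
9 | 3-[2,3-bis(benzyloxy)phenyl]propanoyl chloride | ClC(=O)CCc1cccc(OCc2ccccc2)c1OCc1ccccc1 | intermediate (not isolated)
10 | 3-[2,3-bis(benzyloxy)phenyl]prop-1-en-1-one (arylmethylketene) | O=C=CCc1cccc(OCc2ccccc2)c1OCc1ccccc1 | intermediate (not isolated)
11 | 4-[2,3-bis(benzyloxy)benzyl]-3-ethoxycyclobut-2-en-1-one (racemic) | CCOC1=CC(=O)C1Cc1cccc(OCc2ccccc2)c1OCc1ccccc1 | intermediate
12 | p-toluenesulfonylmethyl isocyanide (TosMIC) | [C-]#[N+]CS(=O)(=O)c1ccc(C)cc1 | starting material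
13 | N-{2-[2,3-bis(benzyloxy)phenyl]-1-(4-methylbenzenesulfonyl)ethenyl}formamide | O=CNC(=Cc1cccc(OCc2ccccc2)c1OCc1ccccc1)S(=O)(=O)c1ccc(C)cc1 | intermediate (not isolated)
14 | 2-[2,3-bis(benzyloxy)phenyl]acetonitrile | N#CCc1cccc(OCc2ccccc2)c1OCc1ccccc1 | intermediate
15 | ethyl 2-[2,3-bis(benzyloxy)phenyl]acetimidate hydrochloride | Cl.CCOC(=N)Cc1cccc(OCc2ccccc2)c1OCc1ccccc1 | intermediate (not isolated)
16 | ethyl 2-[2,3-bis(benzyloxy)phenyl]acetate | CCOC(=O)Cc1cccc(OCc2ccccc2)c1OCc1ccccc1 | intermediate
17 | dibromomethane | BrCBr | starting material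
18 | dibromomethyllithium | [Li]C(Br)Br | intermediate (not isolated)
19 | lithium 3-[2,3-bis(benzyloxy)phenyl]-1,1-dibromoprop-1-en-2-olate | [Li+].[O-]C(Cc1cccc(OCc2ccccc2)c1OCc1ccccc1)=C(Br)Br | intermediate (not isolated)
20 | lithium 3-[2,3-bis(benzyloxy)phenyl]prop-1-yn-1-olate | [Li+].[O-]C#CCc1cccc(OCc2ccccc2)c1OCc1ccccc1 | intermediate (not isolated)
21 | {3-[2,3-bis(benzyloxy)phenyl]prop-1-yn-1-yloxy}triisopropylsilane | CC(C)[Si](C(C)C)(C(C)C)OC#CCc1cccc(OCc2ccccc2)c1OCc1ccccc1 | intermediate
22 | (3Z)-5-[2,3-bis(benzyloxy)phenyl]-3-ethoxypenta-1,3-dien-1-one | O=C=C/C(OCC)=C/Cc1cccc(OCc2ccccc2)c1OCc1ccccc1 | intermediate (not isolated)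
23 | 2-[2,3-bis(benzyloxy)benzyl]-4-{3-[2,3-bis(benzyloxy)phenyl]-1-ethoxyprop-1-en-1-yl}-3-(triisopropylsilyloxy)cyclobut-2-en-1-one (racemic) | O=C1C(Cc2cccc(OCc3ccccc3)c2OCc2ccccc2)=C(O[Si](C(C)C)(C(C)C)C(C)C)C1/C(OCC)=C/Cc1cccc(OCc2ccccc2)c1OCc1ccccc1 | intermediate (not isolated)
24 | 2-[2,3-bis(benzyloxy)benzyl]-7-[2,3-bis(benzyloxy)phenyl]-5-ethoxy-3-(triisopropylsilyloxy)hepta-1,3,5-trien-1-one | O=C=C(Cc1cccc(OCc2ccccc2)c1OCc1ccccc1)/C(O[Si](C(C)C)(C(C)C)C(C)C)=C\C(OCC)=C\Cc1cccc(OCc2ccccc2)c1OCc1ccccc1 | intermediate (not isolated)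
25 | 2,6-bis[2,3-bis(benzyloxy)benzyl]-5-ethoxy-3-(triisopropylsilyloxy)cyclohexa-2,4-dien-1-one (racemic) | O=C1C(Cc2cccc(OCc3ccccc3)c2OCc2ccccc2)=C(O[Si](C(C)C)(C(C)C)C(C)C)C=C(OCC)C1Cc1cccc(OCc2ccccc2)c1OCc1ccccc1 | intermediate (not isolated)
26 | 2,6-bis[2,3-bis(benzyloxy)benzyl]-3-ethoxy-5-(triisopropylsilyloxy)phenol | CCOc1cc(O[Si](C(C)C)(C(C)C)C(C)C)c(Cc2cccc(OCc3ccccc3)c2OCc2ccccc2)c(O)c1Cc1cccc(OCc2ccccc2)c1OCc1ccccc1 | intermediate
27 | {3-(benzyloxy)-2,4-bis[2,3-bis(benzyloxy)benzyl]-5-ethoxyphenoxy}triisopropylsilane | CCOc1cc(O[Si](C(C)C)(C(C)C)C(C)C)c(Cc2cccc(OCc3ccccc3)c2OCc2ccccc2)c(OCc2ccccc2)c1Cc1cccc(OCc2ccccc2)c1OCc1ccccc1 | intermediate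
28 | 3-(benzyloxy)-2,4-bis[2,3-bis(benzyloxy)benzyl]-5-ethoxyphenol | CCOc1cc(O)c(Cc2cccc(OCc3ccccc3)c2OCc2ccccc2)c(OCc2ccccc2)c1Cc1cccc(OCc2ccccc2)c1OCc1ccccc1 | intermediate
29 | ethyl (R)-3-hydroxy-3-phenylpropanoate | CCOC(=O)C[C@@H](O)c1ccccc1 | starting material
30 | ethyl (3S)-3-{3-(benzyloxy)-2,4-bis[2,3-bis(benzyloxy)benzyl]-5-ethoxyphenoxy}-3-phenylpropanoate | CCOC(=O)C[C@H](Oc1cc(OCC)c(Cc2cccc(OCc3ccccc3)c2OCc2ccccc2)c(OCc2ccccc2)c1Cc1cccc(OCc2ccccc2)c1OCc1ccccc1)c1ccccc1 | intermediate
31 | (3S)-3-{3-(benzyloxy)-2,4-bis[2,3-bis(benzyloxy)benzyl]-5-ethoxyphenoxy}-3-phenylpropanoic acid | OC(=O)C[C@H](Oc1cc(OCC)c(Cc2cccc(OCc3ccccc3)c2OCc2ccccc2)c(OCc2ccccc2)c1Cc1cccc(OCc2ccccc2)c1OCc1ccccc1)c1ccccc1 | intermediate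
32 | (3S)-3-{3-(benzyloxy)-2,4-bis[2,3-bis(benzyloxy)benzyl]-5-ethoxyphenoxy}-3-phenylpropanoic trifluoroacetic anhydride | O=C(C[C@H](Oc1cc(OCC)c(Cc2cccc(OCc3ccccc3)c2OCc2ccccc2)c(OCc2ccccc2)c1Cc1cccc(OCc2ccccc2)c1OCc1ccccc1)c1ccccc1)OC(=O)C(F)(F)F | intermediate (not isolated)
33 | (2S)-7-(benzyloxy)-6,8-bis[2,3-bis(benzyloxy)benzyl]-5-ethoxy-2-phenylchroman-4-one | O=C1C[C@@H](c2ccccc2)Oc2c(Cc3cccc(OCc4ccccc4)c3OCc3ccccc3)c(OCc3ccccc3)c(Cc3cccc(OCc4ccccc4)c3OCc3ccccc3)c(OCC)c21 | intermediate
34 | (2S)-6,8-bis(2,3-dihydroxybenzyl)-5,7-dihydroxy-2-phenylchroman-4-one | O=C1C[C@@H](c2ccccc2)Oc2c(Cc3cccc(O)c3O)c(O)c(Cc3cccc(O)c3O)c(O)c21 | target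

## Step count and least certain steps

Total: 13 steps. Longest linear sequence: 11 steps (1, 4, 5, 6, 7, 8, 9, 10, 11, 12, 13). The cyclobutenone branch (1, 2, 3) joins at step 7.

**Step 7 (key step).** The donor-substituted four-membered ring of 11 may be reluctant to open at temperatures that 21 tolerates. If it does open, dimerisation of 22 or its capture by the phenol already formed may outrun the cycloaddition. Fallback, from 7 back to 26, generating the same vinylketene by base and not by heat:
- 7 would be activated with carbonyldiimidazole and acylated onto the magnesium enolate of potassium ethyl malonate (MgCl2, Et3N) to give ethyl 5-[2,3-bis(benzyloxy)phenyl]-3-oxopentanoate F1.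
- Triethyl orthoformate with catalytic acid in ethanol would give ethyl (E)-5-[2,3-bis(benzyloxy)phenyl]-3-ethoxypent-2-enoate F2.
- Saponification would give (E)-5-[2,3-bis(benzyloxy)phenyl]-3-ethoxypent-2-enoic acid F3, and oxalyl chloride would give (E)-5-[2,3-bis(benzyloxy)phenyl]-3-ethoxypent-2-enoyl chloride F4.
- Et3N at room temperature in the presence of 21 would remove HCl from F4 across the acyl and γ positions to give 22 directly. Trapping by 21 gives 23, and gentle heating carries 23 on to 26.

**Step 6.** Dibromomethyllithium may deprotonate the acidic benzylic α-position of 16 in competition with addition to the ester carbonyl, and excess butyllithium may attack the benzylic ether positions. Fallback, from 2 back to 21, by oxidation of an acetylide and not by ester homologation: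
- NaBH4 would reduce 2 to [2,3-bis(benzyloxy)phenyl]methanol F5, and PBr3 would give 1,2-bis(benzyloxy)-3-(bromomethyl)benzene F6.
- CuBr-catalysed coupling with ethynylmagnesium bromide would give 1,2-bis(benzyloxy)-3-(prop-2-yn-1-yl)benzene F7.
- Deprotonation with n-BuLi and oxygen transfer from lithium tert-butyl peroxide would give the same ynolate 20, which triisopropylsilyl triflate silylates at oxygen to 21.

**Step 3.** Self-addition of the monosubstituted ketene 10 (dimerisation) may compete with its capture by 8, and the enol ether may be lost by hydrolysis during isolation. Fallback, from 16 back to 11, making the ketene slowly and without amine salt: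
- 16 would be saponified to 2-[2,3-bis(benzyloxy)phenyl]acetic acid F8.
- Activation with oxalyl chloride and acylation of trimethylsilyldiazomethane would give 1-[2,3-bis(benzyloxy)phenyl]-3-diazopropan-2-one F9.
- Photochemical Wolff rearrangement of F9 in the presence of excess 8 would release 10 at low stationary concentration, and cycloaddition gives 11.

**Step 10.** β-Elimination of the activated alcohol to the cinnamate, sluggish attack by the hindered phenoxide, or partial ionisation at the benzylic carbon may erode inversion. Fallback, from 28 back to 33, setting C2 by catalysis and bypassing steps 11 and 12 as well: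
- C-acetylation of 28 at C4a (acetic acid with trifluoroacetic anhydride, then mild methanolysis of any aryl acetate) would give 1-{4-(benzyloxy)-3,5-bis[2,3-bis(benzyloxy)benzyl]-6-ethoxy-2-hydroxyphenyl}ethan-1-one F10.
- Condensation with N,N-dimethylformamide dimethyl acetal and acid-induced ring closure would give 7-(benzyloxy)-6,8-bis[2,3-bis(benzyloxy)benzyl]-5-ethoxy-4H-chromen-4-one F11.
- Asymmetric conjugate addition of phenylboronic acid to F11, with Pd(OCOCF3)2 and the enantiomer of the tert-butyl pyridine–oxazoline ligand that leads to the (S) product, would give 33.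

**Step 13.** Cleavage of the chelated ethyl ether may be incomplete (ethyl is slower than methyl), benzyl cations may transfer to ring carbons, and prolonged Lewis acid contact may open ring C and erode C2. Fallback, from 33 back to 34, separating the two deprotections:
- Hydrogenolysis of 33 (H2, Pd/C, EtOAc/MeOH) would remove the five benzyl groups under neutral conditions to give (2S)-6,8-bis(2,3-dihydroxybenzyl)-5-ethoxy-7-hydroxy-2-phenylchroman-4-one F12.
- BBr3 in CH2Cl2 at low temperature would then cleave the single ethyl ether of F12 to give 34.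

## Further compounds

F1 | step 7 | ethyl 5-[2,3-bis(benzyloxy)phenyl]-3-oxopentanoate | CCOC(=O)CC(=O)CCc1cccc(OCc2ccccc2)c1OCc1ccccc1
F2 | step 7 | ethyl (E)-5-[2,3-bis(benzyloxy)phenyl]-3-ethoxypent-2-enoate | CCOC(=O)/C=C(/OCC)CCc1cccc(OCc2ccccc2)c1OCc1ccccc1
F3 | step 7 | (E)-5-[2,3-bis(benzyloxy)phenyl]-3-ethoxypent-2-enoic acid | OC(=O)/C=C(/OCC)CCc1cccc(OCc2ccccc2)c1OCc1ccccc1
F4 | step 7 | (E)-5-[2,3-bis(benzyloxy)phenyl]-3-ethoxypent-2-enoyl chloride | ClC(=O)/C=C(/OCC)CCc1cccc(OCc2ccccc2)c1OCc1ccccc1
F5 | step 6 | [2,3-bis(benzyloxy)phenyl]methanol | OCc1cccc(OCc2ccccc2)c1OCc1ccccc1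
F6 | step 6 | 1,2-bis(benzyloxy)-3-(bromomethyl)benzene | BrCc1cccc(OCc2ccccc2)c1OCc1ccccc1
F7 | step 6 | 1,2-bis(benzyloxy)-3-(prop-2-yn-1-yl)benzene | C#CCc1cccc(OCc2ccccc2)c1OCc1ccccc1
F8 | step 3 | 2-[2,3-bis(benzyloxy)phenyl]acetic acid | OC(=O)Cc1cccc(OCc2ccccc2)c1OCc1ccccc1
F9 | step 3 | 1-[2,3-bis(benzyloxy)phenyl]-3-diazopropan-2-one | [N-]=[N+]=CC(=O)Cc1cccc(OCc2ccccc2)c1OCc1ccccc1
F10 | step 10 | 1-{4-(benzyloxy)-3,5-bis[2,3-bis(benzyloxy)benzyl]-6-ethoxy-2-hydroxyphenyl}ethan-1-one | CC(=O)c1c(O)c(Cc2cccc(OCc3ccccc3)c2OCc2ccccc2)c(OCc2ccccc2)c(Cc2cccc(OCc3ccccc3)c2OCc2ccccc2)c1OCC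
F11 | step 10 | 7-(benzyloxy)-6,8-bis[2,3-bis(benzyloxy)benzyl]-5-ethoxy-4H-chromen-4-one | O=c1ccoc2c(Cc3cccc(OCc4ccccc4)c3OCc3ccccc3)c(OCc3ccccc3)c(Cc3cccc(OCc4ccccc4)c3OCc3ccccc3)c(OCC)c12
F12 | step 13 | (2S)-6,8-bis(2,3-dihydroxybenzyl)-5-ethoxy-7-hydroxy-2-phenylchroman-4-one | O=C1C[C@@H](c2ccccc2)Oc2c(Cc3cccc(O)c3O)c(O)c(Cc3cccc(O)c3O)c(OCC)c21
A1 | alternative 1 | (2S)-5,7-dihydroxy-2-phenylchroman-4-one ((S)-pinocembrin) | O=C1C[C@@H](c2ccccc2)Oc2cc(O)cc(O)c21
A2 | alternative 1 | (2S)-6,8-bis[(dimethylamino)methyl]-5,7-dihydroxy-2-phenylchroman-4-one | O=C1C[C@@H](c2ccccc2)Oc2c(CN(C)C)c(O)c(CN(C)C)c(O)c21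
A3 | alternative 1 | [2,3-bis(benzyloxy)phenyl]boronic acid | OB(O)c1cccc(OCc2ccccc2)c1OCc1ccccc1
A4 | alternative 1 | (2S)-6,8-bis[2,3-bis(benzyloxy)benzyl]-5,7-dihydroxy-2-phenylchroman-4-one | O=C1C[C@@H](c2ccccc2)Oc2c(Cc3cccc(OCc4ccccc4)c3OCc3ccccc3)c(O)c(Cc3cccc(OCc4ccccc4)c3OCc3ccccc3)c(O)c21
A5 | alternative 2 | (5S)-5-{3-[2,3-bis(benzyloxy)phenyl]prop-1-yn-1-yloxy}-1-ethoxy-5-phenylpent-1-yn-3-one | CCOC#CC(=O)C[C@@H](c1ccccc1)OC#CCc1cccc(OCc2ccccc2)c1OCc1ccccc1
A6 | alternative 2 | (2S)-6,8-bis[2,3-bis(benzyloxy)benzyl]-5-ethoxy-2-phenyl-7-(triisopropylsilyloxy)chroman-4-one | O=C1C[C@@H](c2ccccc2)Oc2c(Cc3cccc(OCc4ccccc4)c3OCc3ccccc3)c(O[Si](C(C)C)(C(C)C)C(C)C)c(Cc3cccc(OCc4ccccc4)c3OCc3ccccc3)c(OCC)c21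
A7 | alternative 3 | 1-{2,4,6-tris(benzyloxy)-3,5-bis[2,3-bis(benzyloxy)benzyl]phenyl}-2-diazoethan-1-one | [N-]=[N+]=CC(=O)c1c(OCc2ccccc2)c(Cc2cccc(OCc3ccccc3)c2OCc2ccccc2)c(OCc2ccccc2)c(Cc2cccc(OCc3ccccc3)c2OCc2ccccc2)c1OCc1ccccc1
A8 | alternative 3 | (2S)-5,7-bis(benzyloxy)-6,8-bis[2,3-bis(benzyloxy)benzyl]-2-phenylchroman-4-one | O=C1C[C@@H](c2ccccc2)Oc2c(Cc3cccc(OCc4ccccc4)c3OCc3ccccc3)c(OCc3ccccc3)c(Cc3cccc(OCc4ccccc4)c3OCc3ccccc3)c(OCc3ccccc3)c21
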